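Take the easy entry first: each X costs one J and one D, and less J is charged than D, so J is the limiting reagent and its books are the ones to keep.

    D + E → D.E (k1 = 63000 L mol⁻¹ s⁻¹)
    J + D.E → J.D.E (k2 = 9200 L mol⁻¹ s⁻¹)
    J.D.E → E + X (k3 = 1.1 s⁻¹)
    D + J.D.E → G (k4 = 13 L mol⁻¹ s⁻¹)

J 0.50 mM; D 0.750 mM; E 5.0 µM

- the form that holds most of the catalyst when 30 % of the J are converted (D.E / J.D.E / E / G)
- its share of the catalyst then
- apparent order in D when 30 % of the J are converted (percent change of the rate of making X for one percent more D charged)

My own reckoning, at 30 % conversion, in fractions of the charge:

1. Of the J, about 30 % stands as X and about 70.0 % is free, since J.D.E and G together can hold 1.00 % of it at the very most. D stands at about 80.0 % of its own charge.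

2. Turn the constants into rates at the charged amounts. E leaves at 2800 min⁻¹, D.E at 280 min⁻¹, and J.D.E at 66 min⁻¹ towards X but 0.58 min⁻¹ towards G.

3. J.D.E feeds both exits, so the catalyst lost to G per X made is the G step's constant times D, over the X step's constant. Call this the leak: 0.886 % at D as charged.

4. You have 100 J per catalyst, and D averages 90.0 % of its charge so far. Multiplying these by the leak and the conversion, I reckon G at 23.9 % of the catalyst.

5. The live 76.1 % divides by time spent per round: 0.909 s as J.D.E, 0.311 s as D.E, 0.0265 s as E. That gives J.D.E 55.5 %, D.E 19.0 % and E 1.61 %. With G, the books close. J.D.E holds most, so it is the resting state.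

6. One percent more D charged changes the live catalyst by −0.350 percent and the round's share in J.D.E by 0.0265 percent, so I commit to an order of −0.323.

The forecast says J.D.E, 55 % and −0.32, reasoning that “about 0.8 % is lost per turnover over 30 turnovers”. On share and order it stands where I stand.

The flask gives J.D.E at 56.0 % of the catalyst and an order of −0.31. G then holds 23.2 %, at 0.668 min. Now put the leak to the flask with twice the D charged: the leak becomes 1.77 %, D averages 95.0 % of that charge, and G at 30 % conversion comes to 50.5 %. By this reckoning live catalyst goes from 76.1 % to 49.5 %, a factor of 0.650. The rate in that flask stood at 0.672 of this flask's rate.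

The rate constants are made up; the run is a simulation.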